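## Structural features

The target 23 is the methyl ester of a 3-hydroxy-1,2-dioxan-3-ylacetic acid. Its six-membered cyclic peroxide (O1–O2–C3–C4–C5–C6) has a peroxy-hemiketal carbon C3 that carries the hydroxyl group and the CH2CO2Me arm (C2, C1). C4 carries a methyl group. C6 is fully substituted: methyl, ring oxygen, C5, and the chain C7–C16, which has a methyl branch at C8 and a phenyl group on C16. There are four stereocentres, C3 (S), C4 (R), C6 (S) and C8 (R). C3 and C4 are adjacent; C4/C6 and C6/C8 are 1,3-related through the methylene groups C5 and C7. The O–O bond does not tolerate hydrogenation catalysts, phosphines, strong hydride donors or organometallic reagents. The hemiketal is the ring form of a δ-hydroperoxy β-keto ester and is therefore base-sensitive. C3 is not the real problem, because it equilibrates through the open form towards the isomer with axial hydroxyl and equatorial C4 methyl and acetate arm, which is 23. The real difficulty is the tertiary peroxide carbon C6, which needs a defined configuration relative to two unfunctionalised methyl-bearing carbons, together with the absolute configuration of all three. The key step exploits the latent symmetry of the C3–C9 segment: with identical groups at C3 and C9, a mirror plane runs through C6, its methyl group and the O–O bond, so C4 and C8 are mirror-related and C6 is pseudoasymmetric, and telling the two chain ends apart fixes C4, C6 and C8 together.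

## Logic of the disconnections

**23 to 21 (through 22).** The hemiketal bond C3–O2 is cut. Compound 23 is the ring tautomer of 22, so the forward closure is spontaneous and thermodynamically controlled. The ring and the C3 stereocentre disappear from the problem. The demand is that the hydroperoxide of 21 be unmasked last and without base.

**21 to 19 (through 20).** The C2–C3 bond is cut, the β-keto ester retron. The two-carbon ester unit comes from a malonate half-ester, which leaves the robust acid 19. The forward acylation must be close to neutral, so that C4 (α to the activated carboxyl) and the silyl peroxide survive.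

**19 to 18, then to 14 and 16 (through 17).** The C9–C10 bond is cut as a C=C bond. Carbonyl olefination followed by diimide reduction is one of the few carbon–carbon constructions that tolerate an O–O bond. The whole C10–C16 phenylalkyl tail is removed, leaving a seven-carbon chain. The forward step must work in the presence of a carboxylic acid and must not epimerise C8.

**14 to 13, 12 and 11.** No skeletal bond is cut; only oxidation levels and one protecting group change (C9 aldehyde from alcohol from acetate, C3 acid from alcohol). This reveals 11, in which the two ends differ only by an acetyl group. The forward steps must remove the acetate without base and oxidise without epimerising C4 or C8.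

**11 to 9 and 10.** Only the acetyl C–O bond at C9 is cut. Its removal gives the meso compound 9, so three stereocentres of defined absolute configuration collapse into a problem of relative configuration. The forward step needs a reagent that distinguishes enantiotopic termini six bonds apart, which only an enzyme can do.

**9 to 7 (through 8).** C3 and C9 are reconnected as a cis double bond in a seven-membered ring. The ring holds the methyl groups at C4 and C8 cis and makes 9 available by oxidative cleavage and reduction. The cleavage must spare the silyl peroxide and the two α-methyl centres.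

**7 to 6.** The C6–O bond is cut, and the exocyclic carbon loses the hydrogen that made it the C6 methyl group. Radical hydroperoxidation installs the tertiary peroxide already silylated, and the precursor 6 is a simple hydrocarbon diene. The forward step must react only at the 1,1-disubstituted double bond and deliver oxygen trans to the two ring methyl groups.

**6 to 5.** The exocyclic C=C bond is cut to a ketone. This is a routine methylenation with no stereochemical demand.

**5 to 2 and 3 (through 4).** The C4–C5 and C7–C8 bonds are cut together. A [4+3] cycloaddition builds the ring from a three-carbon and a six-carbon piece, both achiral. The forward step must bond suprafacially to the diene so that its E,E geometry becomes the cis relationship of the methyl groups.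

**2 to 1, and 16 to 15.** An enol-ether C=C bond is formed by loss of methanol from a ketal, and a C–P bond by quaternisation. Both lead back to purchasable compounds without further demands.

## Other disconnections considered

**Alternative 1:** The cut is made at C4–C5 and C7–C8 at once. In the forward direction a 2-oxyallyl cation adds across the termini of an E,E-configured hexadiene to give the meso cycloheptenone A1.
- In favour: two carbon–carbon bonds and the ring template form in one operation, and the cis relationship of the future C4 and C8 methyl groups follows from the diene geometry.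
- Against: A1 is achiral, so no absolute configuration is created. An acyclic diene must react through its minor s-cis conformer, so efficiency is expected to be modest. Silver is used stoichiometrically.
- Comparison: on skeletal construction this step is better than the lipase step, which forms no skeletal bond. On stereochemical information it is weaker, giving two relative centres against three absolute ones. On step economy the two are equal, because A1 is compound 5 of the chosen route; making the cycloaddition the centrepiece would still require a desymmetrisation or resolution afterwards.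

**Alternative 2:** The cut is made at C9–C10. In the forward direction the half-ester A3 and an excess of 8-phenyloctanoic acid A4 are electrolysed at platinum in methanol (mixed Kolbe coupling); both carboxylates lose CO2 and the two primary radicals combine to the ester A2, whose ester carbon is the future C6.
- In favour: the coupling needs no protecting groups, and the stereocentre of A3 is β to the radical centre and should not be touched. The saturated tail is in place before any peroxide exists, so no ylide or diimide meets an O–O bond; on this point the alternative is better than the chosen plan.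
- Against: cross-coupling is statistical, so the cheap acid must be used in excess and both symmetrical dimers removed. Only C8 is set, and C6 would later be created on an open chain with no ring to bias it.
- Comparison: the mechanism is simple and its absolute configuration can also originate from an enzyme-differentiated prochiral diester, so it is equal on the source of chirality. It delivers one stereocentre against three and needs a second chiral building block and a fragment union, so the overall length is comparable or greater.

**Alternative 3:** The cut is made at C5–C6. In the forward direction the thioester A6 (made from A2) is coupled with the ester-bearing alkylzinc iodide A7 under PdCl2(PPh3)2 catalysis (Fukuyama coupling; the divalent palladium precatalyst is reduced in situ to zerovalent palladium) to give the γ-keto ester A5 with C4 and C8 set and the C3–C16 chain complete.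
- In favour: the route is convergent, and the ketone synthesis is chemoselective (the organozinc tolerates the ester and does not add twice). Both stereocentres come from independently secured enantiopure pieces, so the absolute configuration does not depend on an untested enzyme–substrate fit; on convergence and on this reliability the alternative is better.
- Against: C6 arrives as an open-chain ketone, so methylenation and radical peroxidation would have no controlling element and should give both C6 epimers. The C3 ester must still be turned into the β-keto ester in the presence of the peroxide.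
- Comparison: the structure is assembled more convergently and the palladium step is mechanistically well understood. The chosen plan is stronger where the target is hardest, because it creates C6 on a ring whose two methyl groups bias the face. Step economy is about equal once the preparation of A6 and A7 is counted.

Key step: step 6

Assumption: carbons are numbered as in the open-chain form of 23 (C1 ester carbonyl, C3 hemiketal carbon, C6 peroxide carbon, C16 benzylic carbon), and the lipase is taken to acetylate the hydroxymethyl group on the (S)-configured carbon of 9, as it does with simpler meso 2-methyl-branched diols; the opposite preference is covered by the fallback to step 6.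

## Route

Step 1
Reactants: 1 1-bromo-2,2-dimethoxypropane
Product: 2 3-bromo-2-methoxyprop-1-ene (2-methoxyallyl bromide)
Conditions: i-Pr2NEt·TsOH (cat.), neat, 150 °C, MeOH distilled off
Reagents that add atoms: none
Why: Acid-catalysed elimination of methanol from the ketal gives the enol ether, and removal of methanol drives it; only the allylic bromide ionises in step 2, so vinylic isomers formed alongside are inert.

Step 2
Reactants: 2 3-bromo-2-methoxyprop-1-ene; 3 (2E,4E)-hexa-2,4-diene
Product: 5 (3R,6S)-3,6-dimethylcyclohept-4-en-1-one (cis; meso), via mixed ketal trifluoroacetate 4 (not isolated)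
Conditions: AgO2CCF3, Na2CO3, 3 (excess), pentane, 0 °C to rt, dark; then dilute aq. HNO3
Reagents that add atoms: water, O
Why: Silver-assisted ionisation gives the 2-methoxyallyl cation, which adds across the s-cis diene in a [4+3] cycloaddition; bonding is suprafacial on the diene, so the E,E geometry becomes the cis (meso) relationship of the two methyl-bearing carbons. The oxocarbenium ion is captured as 4 and hydrolysed to the ketone on work-up.

Step 3
Reactants: 5 (3R,6S)-3,6-dimethylcyclohept-4-en-1-one
Product: 6 (3R,7S)-3,7-dimethyl-5-methylidenecyclohept-1-ene (cis; meso)
Conditions: Ph3PCH3Br, KOtBu, THF, 0 °C to rt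
Reagents that add atoms: methyltriphenylphosphonium bromide, C[P+](c1ccccc1)(c1ccccc1)c1ccccc1.[Br-]
Why: Wittig methylenation of an unhindered, non-conjugated ketone; the methyl-bearing carbons are β to the carbonyl and cannot epimerise.

Step 4
Reactants: 6 (3R,7S)-3,7-dimethyl-5-methylidenecyclohept-1-ene
Product: 7 triethyl{[(1s,3R,6S)-1,3,6-trimethylcyclohept-4-en-1-yl]peroxy}silane (three methyl groups cis; silylperoxy group trans to them)
Conditions: Co(acac)2 (cat.), O2 (1 atm), Et3SiH, ClCH2CH2Cl, rt
Reagents that add atoms: dioxygen, O=O; triethylsilane, CC[SiH](CC)CC
Why: Mukaiyama–Isayama silylperoxidation: hydrogen-atom transfer from a cobalt hydride to the 1,1-disubstituted alkene gives the tertiary radical, O2 traps it and Et3SiH converts the cobalt peroxide into the silyl peroxide, while the cis-1,2-disubstituted ring alkene should react far more slowly. With both ring methyl groups equatorial in the chair cycloheptene, axial capture of O2 puts the O–O bond trans to them and the new methyl group equatorial, which is the relative configuration needed at C6; the minor epimer (also meso) is removed by chromatography.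

Step 5
Reactants: 7 triethyl{[(1s,3R,6S)-1,3,6-trimethylcyclohept-4-en-1-yl]peroxy}silane
Product: 9 (2R,4s,6S)-2,4,6-trimethyl-4-[(triethylsilyl)peroxy]heptane-1,7-diol (meso), via secondary ozonide 8 (not isolated)
Conditions: O3, CH2Cl2, −78 °C; then NaBH4, EtOH, −78 to 0 °C
Reagents that add atoms: ozone, [O-][O+]=O
Why: Ozonolysis cleaves the only remaining C=C bond and cold borohydride reduces the ozonide straight to the diol, so the α-methyl aldehydes do not accumulate and C4 and C8 keep their configuration; a hindered tertiary silyl peroxide should tolerate ozone and brief cold borohydride.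

Step 6
Reactants: 9 (2R,4s,6S)-2,4,6-trimethyl-4-[(triethylsilyl)peroxy]heptane-1,7-diol; 10 vinyl acetate
Product: 11 (2S,4R,6R)-7-hydroxy-2,4,6-trimethyl-4-[(triethylsilyl)peroxy]heptyl acetate
Conditions: Pseudomonas fluorescens lipase, 10 (excess), tert-butyl methyl ether, 25 °C
Reagents that add atoms: none
Why: This is a lipase-catalysed irreversible transesterification: the active-site serine is acetylated by vinyl acetate, the released vinyl alcohol tautomerises to acetaldehyde, and the acetyl-enzyme passes the acyl group to one hydroxymethyl group of 9. The closest known reaction type is the monoacetylation of meso 2-methyl-branched α,ω-diols such as meso-2,4-dimethylpentane-1,5-diol by Pseudomonas lipases. No ring is closed and no skeletal bond is formed. Because the two termini are enantiotopic, acylating one of them turns the mirror-related carbons C4 and C8 and the pseudoasymmetric C6 into three stereocentres of defined absolute configuration at once; the controlling element is the chiral binding site of the enzyme, which reads the methyl-bearing carbon next to the reacting CH2OH. By analogy with the simpler diols the hydroxymethyl group on the (S)-configured carbon should react, leaving the free hydroxyl at the future C3 and the acetate at the future C9. The selectivity needed is between two primary alcohols that differ only as mirror images; the substrate secures it by placing a methyl group against a large branched alkyl group directly beside each carbinol, while the hindered silyl peroxide is remote and not a substrate for a serine hydrolase. A little over-acetylation to the meso diacetate should consume the minor enantiomer of 11 preferentially and so raise its enantiomeric purity.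

Step 7
Reactants: 11 (2S,4R,6R)-7-hydroxy-2,4,6-trimethyl-4-[(triethylsilyl)peroxy]heptyl acetate
Product: 12 (2R,4S,6S)-7-(acetyloxy)-2,4,6-trimethyl-4-[(triethylsilyl)peroxy]heptanoic acid
Conditions: TEMPO (cat.), NaClO2, NaOCl (cat.), MeCN/NaH2PO4–Na2HPO4 buffer (pH 6.7), 35 °C
Reagents that add atoms: sodium chlorite, [Na+].[O-]Cl=O
Why: TEMPO-catalysed oxidation to the aldehyde followed in the same flask by Pinnick-type chlorite oxidation gives the acid near neutral pH, conditions that spare α-stereocentres, esters and silyl groups.

Step 8
Reactants: 12 (2R,4S,6S)-7-(acetyloxy)-2,4,6-trimethyl-4-[(triethylsilyl)peroxy]heptanoic acid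
Product: 13 (2R,4S,6S)-7-hydroxy-2,4,6-trimethyl-4-[(triethylsilyl)peroxy]heptanoic acid
Conditions: Pseudomonas fluorescens lipase, NaH2PO4–Na2HPO4 buffer (pH 7)/acetone, 25 °C
Reagents that add atoms: none
Why: Enzymatic hydrolysis of a primary acetate at neutral pH; the acetate sits on the terminus the enzyme recognises best, and neutral buffer avoids the loss of the silyl group from the peroxide that methanolic base would risk.

Step 9
Reactants: 13 (2R,4S,6S)-7-hydroxy-2,4,6-trimethyl-4-[(triethylsilyl)peroxy]heptanoic acid
Product: 14 (2R,4S,6S)-2,4,6-trimethyl-7-oxo-4-[(triethylsilyl)peroxy]heptanoic acid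
Conditions: Dess–Martin periodinane, pyridine, CH2Cl2, 0 °C to rt
Reagents that add atoms: none
Why: Dess–Martin oxidation of a primary alcohol to the aldehyde under buffered, non-basic conditions leaves the carboxylic acid and the silyl peroxide untouched and should not epimerise the α-methyl centre C8.

Step 10
Reactants: 15 (7-bromoheptyl)benzene
Product: 16 triphenyl(7-phenylheptyl)phosphonium bromide
Conditions: PPh3, MeCN, reflux
Reagents that add atoms: triphenylphosphine, c1ccc(cc1)P(c1ccccc1)c1ccccc1
Why: SN2 quaternisation of triphenylphosphine by a primary alkyl bromide.

Step 11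
Reactants: 14 (2R,4S,6S)-2,4,6-trimethyl-7-oxo-4-[(triethylsilyl)peroxy]heptanoic acid; 16 triphenyl(7-phenylheptyl)phosphonium bromide
Product: 18 (2R,4S,6S,7Z)-2,4,6-trimethyl-14-phenyl-4-[(triethylsilyl)peroxy]tetradec-7-enoic acid, via phosphorus ylide 17 (not isolated)
Conditions: 16 (2.5 equiv), NaN(SiMe3)2 (2.4 equiv), THF, −78 °C; then 14, −78 to 0 °C
Reagents that add atoms: none
Why: Wittig olefination with a non-stabilised ylide: the first equivalent is consumed by the carboxylic acid, whose carboxylate is inert, and the excess adds to the aldehyde at low temperature faster than it deprotonates C8 or attacks the peroxide. The alkene geometry (mainly Z) is irrelevant because the double bond is reduced in step 12.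

Step 12
Reactants: 18 (2R,4S,6S,7Z)-2,4,6-trimethyl-14-phenyl-4-[(triethylsilyl)peroxy]tetradec-7-enoic acid
Product: 19 (2R,4S,6R)-2,4,6-trimethyl-14-phenyl-4-[(triethylsilyl)peroxy]tetradecanoic acid
Conditions: 2-nitrobenzenesulfonyl hydrazide, Et3N, CH2Cl2, rt
Reagents that add atoms: none
Why: Diimide generated from the sulfonyl hydrazide transfers two hydrogens to the C=C bond in a concerted syn fashion and does not reduce O–O bonds or the arene, which is why it replaces catalytic hydrogenation.

Step 13
Reactants: 19 (2R,4S,6R)-2,4,6-trimethyl-14-phenyl-4-[(triethylsilyl)peroxy]tetradecanoic acid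
Product: 21 methyl (4R,6S,8R)-4,6,8-trimethyl-3-oxo-16-phenyl-6-[(triethylsilyl)peroxy]hexadecanoate, via acyl imidazolide 20 (not isolated)
Conditions: 1,1'-carbonyldiimidazole, THF, rt; then KO2CCH2CO2Me, MgCl2, Et3N, MeCN, rt to 40 °C
Reagents that add atoms: methyl potassium malonate, COC(=O)CC(=O)[O-].[K+]
Why: Masamune homologation: the acyl imidazolide acylates the magnesium enolate of the malonate half-ester and decarboxylation gives the β-keto ester under essentially neutral conditions, so C4 and the silyl peroxide are preserved.

Step 14
Reactants: 21 methyl (4R,6S,8R)-4,6,8-trimethyl-3-oxo-16-phenyl-6-[(triethylsilyl)peroxy]hexadecanoate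
Product: 23 methyl 2-[(3S,4R,6S)-3-hydroxy-4,6-dimethyl-6-[(2R)-2-methyl-10-phenyldecyl]-1,2-dioxan-3-yl]acetate, via hydroperoxy keto ester 22 (not isolated)
Conditions: HF·pyridine, THF, 0 °C to rt
Reagents that add atoms: none
Why: Fluoride cleaves the O–Si bond and the freed hydroperoxide adds to the C3 ketone (hemiketalisation, 6-exo-trig) to close the 1,2-dioxane. The hemiketal equilibrates through the open form, so C3 settles with axial hydroxyl (anomeric effect) and equatorial C4 methyl and acetate arm, which is the configuration of 23.

## Compound list

1 | 1-bromo-2,2-dimethoxypropane | COC(C)(CBr)OC | starting material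
2 | 3-bromo-2-methoxyprop-1-ene (2-methoxyallyl bromide) | C=C(OC)CBr | intermediate
3 | (2E,4E)-hexa-2,4-diene | C/C=C/C=C/C | starting material
4 | 1-methoxy-cis-3,6-dimethylcyclohept-4-en-1-yl trifluoroacetate (mixed ketal ester, not isolated) | COC1(OC(=O)C(F)(F)F)C[C@H](C)C=C[C@H](C)C1 | intermediate
5 | (3R,6S)-3,6-dimethylcyclohept-4-en-1-one (cis, meso) | O=C1C[C@H](C)C=C[C@H](C)C1 | intermediate
6 | (3R,7S)-3,7-dimethyl-5-methylidenecyclohept-1-ene (cis, meso) | C=C1C[C@H](C)C=C[C@H](C)C1 | intermediate
7 | triethyl{[(1s,3R,6S)-1,3,6-trimethylcyclohept-4-en-1-yl]peroxy}silane | C[C@]1(OO[Si](CC)(CC)CC)C[C@H](C)C=C[C@H](C)C1 | intermediate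
8 | 2,4,6-trimethyl-4-[(triethylsilyl)peroxy]-8,9,10-trioxabicyclo[5.2.1]decane (secondary ozonide of 7, methyl groups all cis, not isolated) | C[C@]1(OO[Si](CC)(CC)CC)C[C@H](C)C2OC(OO2)[C@H](C)C1 | intermediate
9 | (2R,4s,6S)-2,4,6-trimethyl-4-[(triethylsilyl)peroxy]heptane-1,7-diol (meso) | OC[C@H](C)C[C@@](C)(OO[Si](CC)(CC)CC)C[C@H](C)CO | intermediate
10 | vinyl acetate | C=COC(C)=O | starting material
11 | (2S,4R,6R)-7-hydroxy-2,4,6-trimethyl-4-[(triethylsilyl)peroxy]heptyl acetate | OC[C@H](C)C[C@@](C)(OO[Si](CC)(CC)CC)C[C@H](C)COC(C)=O | intermediate
12 | (2R,4S,6S)-7-(acetyloxy)-2,4,6-trimethyl-4-[(triethylsilyl)peroxy]heptanoic acid | OC(=O)[C@H](C)C[C@@](C)(OO[Si](CC)(CC)CC)C[C@H](C)COC(C)=O | intermediate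
13 | (2R,4S,6S)-7-hydroxy-2,4,6-trimethyl-4-[(triethylsilyl)peroxy]heptanoic acid | OC(=O)[C@H](C)C[C@@](C)(OO[Si](CC)(CC)CC)C[C@H](C)CO | intermediate
14 | (2R,4S,6S)-2,4,6-trimethyl-7-oxo-4-[(triethylsilyl)peroxy]heptanoic acid | OC(=O)[C@H](C)C[C@@](C)(OO[Si](CC)(CC)CC)C[C@H](C)C=O | intermediate
15 | (7-bromoheptyl)benzene | BrCCCCCCCc1ccccc1 | starting material
16 | triphenyl(7-phenylheptyl)phosphonium bromide | [Br-].c1ccccc1CCCCCCC[P+](c1ccccc1)(c1ccccc1)c1ccccc1 | intermediate
17 | triphenyl(7-phenylheptylidene)phosphorane (ylide, not isolated) | c1ccccc1CCCCCCC=P(c1ccccc1)(c1ccccc1)c1ccccc1 | intermediate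
18 | (2R,4S,6S,7Z)-2,4,6-trimethyl-14-phenyl-4-[(triethylsilyl)peroxy]tetradec-7-enoic acid | OC(=O)[C@H](C)C[C@@](C)(OO[Si](CC)(CC)CC)C[C@H](C)/C=C\CCCCCCc1ccccc1 | intermediate
19 | (2R,4S,6R)-2,4,6-trimethyl-14-phenyl-4-[(triethylsilyl)peroxy]tetradecanoic acid | OC(=O)[C@H](C)C[C@@](C)(OO[Si](CC)(CC)CC)C[C@H](C)CCCCCCCCc1ccccc1 | intermediate
20 | (2R,4S,6R)-1-(1H-imidazol-1-yl)-2,4,6-trimethyl-14-phenyl-4-[(triethylsilyl)peroxy]tetradecan-1-one (not isolated) | O=C(n1ccnc1)[C@H](C)C[C@@](C)(OO[Si](CC)(CC)CC)C[C@H](C)CCCCCCCCc1ccccc1 | intermediate
21 | methyl (4R,6S,8R)-4,6,8-trimethyl-3-oxo-16-phenyl-6-[(triethylsilyl)peroxy]hexadecanoate | COC(=O)CC(=O)[C@H](C)C[C@@](C)(OO[Si](CC)(CC)CC)C[C@H](C)CCCCCCCCc1ccccc1 | intermediate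
22 | methyl (4R,6S,8R)-6-hydroperoxy-4,6,8-trimethyl-3-oxo-16-phenylhexadecanoate (not isolated) | COC(=O)CC(=O)[C@H](C)C[C@@](C)(OO)C[C@H](C)CCCCCCCCc1ccccc1 | intermediate
23 | methyl 2-[(3S,4R,6S)-3-hydroxy-4,6-dimethyl-6-[(2R)-2-methyl-10-phenyldecyl]-1,2-dioxan-3-yl]acetate | COC(=O)C[C@]1(O)OO[C@@](C)(C[C@H](C)CCCCCCCCc2ccccc2)C[C@H]1C | target

## Step count and least certain steps

Total step count: 14. Longest linear sequence: 13 steps (steps 1 to 9 and 11 to 14); step 10 is the only side branch. All peroxidic compounds (7 onwards) are to be kept in solution below 40 °C and never distilled.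

**Step 6 (key step).** The most likely failure is incomplete or reversed differentiation of the two enantiotopic hydroxymethyl groups. The large group beside each carbinol is a bulky neopentyl-type chain carrying the silyl peroxide, and it may sit in the enzyme pocket differently from the simple model diols, eroding enantiomeric purity or favouring the other terminus. The fallback sets out from 9 and returns at 19.
- Both hydroxyl groups are acetylated (Ac2O, pyridine) to the meso diacetate F1.
- The same lipase is used in the hydrolytic direction in NaH2PO4–Na2HPO4 buffer. It should remove the acetate from the terminus it would otherwise acylate and leave the enantiomeric monoacetate F2, whose free hydroxyl is at C9. The same compound arises directly if acylation of 9 prefers the other terminus.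
- The ends are then elaborated in reverse order: Dess–Martin oxidation to the aldehyde acetate F3, Wittig reaction with 17 to the alkenyl acetate F4, and diimide reduction to the saturated acetate F5.
- Deacetylation with an unselective esterase (pig liver esterase, pH 7) gives the primary alcohol F6, and TEMPO/NaClO2 oxidation gives 19.

**Step 2.** The most likely failure is diversion of the oxyallyl cation into stepwise alkylation and oligomerisation of the diene, because an acyclic diene is mostly s-trans and only its minor s-cis conformer can close the seven-membered ring. The fallback sets out from 3 and returns at 5. The diene is treated with 1,1,3,3-tetrabromoacetone and Fe2(CO)9 in benzene, an iron-bound oxyallyl species that is known to add to open-chain dienes, giving the dibromo ketone F7. Reductive debromination with Zn(Cu) and NH4Cl in MeOH then gives 5.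

**Step 4.** The most likely failure is poor facial selectivity in the capture of the nearly planar tertiary radical by O2, which is fast and has an early transition state; a second risk is partial hydroperoxidation of the ring alkene. The fallback sets out from 5 and returns at 7, replacing kinetic radical capture by a reversible ionic one.
- MeMgBr in THF gives the tertiary alcohol F8, whose configuration at the carbinol carbon does not matter.
- Aqueous H2O2 (50%) with catalytic H2SO4 at 0 °C exchanges hydroxyl for hydroperoxyl through the tertiary cation. Because ionisation is reversible, the epimers should equilibrate towards the hydroperoxide F9, which has the ring-bound methyl group equatorial and the O–O bond axial.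
- Et3SiCl and imidazole in CH2Cl2 then give 7.

**Step 5.** The most likely failure is attack of ethoxide or borohydride at silicon, which would unmask the hydroperoxide and let it be reduced; a second risk is epimerisation α to the transient aldehydes. The fallback sets out from 7 and returns at 9, avoiding both ozone and alcoholic borohydride.
- Dihydroxylation with K2OsO2(OH)4 (cat.) and N-methylmorpholine N-oxide in acetone/water gives the ring diol F10.
- NaIO4 in buffered THF/water cleaves it to the meso dialdehyde F11 (Lemieux–Johnson-type sequence).
- The non-basic hydride donor NaBH(OAc)3 in CH2Cl2 reduces F11 to 9.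

**Step 11.** The most likely failure is sequestration of the substrate as a poorly soluble carboxylate salt after proton transfer to the ylide, so that olefination is slow and C8 epimerises as the mixture warms. The fallback sets out from 12 and returns at 21, moving the homologation ahead of the olefination.
- The Masamune conditions of step 13 applied to 12 give the acetoxy β-keto ester F12.
- Lipase-catalysed methanolysis (Candida antarctica lipase B, MeOH, tert-butyl methyl ether; any ester exchange at C1 is degenerate) gives the hydroxy β-keto ester F13.
- TEMPO/PhI(OAc)2 in CH2Cl2 gives the aldehyde F14.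
- Wittig reaction with two equivalents of 17, the first of which forms a soluble chelated enolate that also shields the C3 ketone, gives the alkenyl β-keto ester F15.
- Diimide reduction as in step 12 gives 21.

## Further compounds

F1 | step 6 | (2R,4s,6S)-2,4,6-trimethyl-4-[(triethylsilyl)peroxy]heptane-1,7-diyl diacetate (meso diacetate) | CC(=O)OC[C@H](C)C[C@@](C)(OO[Si](CC)(CC)CC)C[C@H](C)COC(C)=O
F2 | step 6 | (2R,4S,6S)-7-hydroxy-2,4,6-trimethyl-4-[(triethylsilyl)peroxy]heptyl acetate (enantiomer of 11) | CC(=O)OC[C@H](C)C[C@@](C)(OO[Si](CC)(CC)CC)C[C@H](C)CO
F3 | step 6 | (2R,4R,6S)-2,4,6-trimethyl-7-oxo-4-[(triethylsilyl)peroxy]heptyl acetate | CC(=O)OC[C@H](C)C[C@@](C)(OO[Si](CC)(CC)CC)C[C@H](C)C=O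
F4 | step 6 | (2R,4S,6S,7Z)-2,4,6-trimethyl-14-phenyl-4-[(triethylsilyl)peroxy]tetradec-7-en-1-yl acetate | CC(=O)OC[C@H](C)C[C@@](C)(OO[Si](CC)(CC)CC)C[C@H](C)/C=C\CCCCCCc1ccccc1
F5 | step 6 | (2R,4S,6R)-2,4,6-trimethyl-14-phenyl-4-[(triethylsilyl)peroxy]tetradecyl acetate | CC(=O)OC[C@H](C)C[C@@](C)(OO[Si](CC)(CC)CC)C[C@H](C)CCCCCCCCc1ccccc1
F6 | step 6 | (2R,4S,6R)-2,4,6-trimethyl-14-phenyl-4-[(triethylsilyl)peroxy]tetradecan-1-ol | OC[C@H](C)C[C@@](C)(OO[Si](CC)(CC)CC)C[C@H](C)CCCCCCCCc1ccccc1
F7 | step 2 | 2,7-dibromo-cis-3,6-dimethylcyclohept-4-en-1-one (bromine configurations unspecified) | O=C1C(Br)[C@H](C)C=C[C@H](C)C1Br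
F8 | step 4 | cis-3,6-dimethyl-1-methylcyclohept-4-en-1-ol, that is 1,3,6-trimethylcyclohept-4-en-1-ol (carbinol configuration unspecified) | CC1(O)C[C@H](C)C=C[C@H](C)C1
F9 | step 4 | (1s,3R,6S)-1-hydroperoxy-1,3,6-trimethylcyclohept-4-ene | C[C@]1(OO)C[C@H](C)C=C[C@H](C)C1
F10 | step 5 | 3,5,7-trimethyl-5-[(triethylsilyl)peroxy]cycloheptane-1,2-diol (methyl groups all cis, cis-diol) | C[C@]1(OO[Si](CC)(CC)CC)C[C@H](C)C(O)C(O)[C@H](C)C1
F11 | step 5 | (2R,4s,6S)-2,4,6-trimethyl-4-[(triethylsilyl)peroxy]heptanedial (meso) | O=C[C@H](C)C[C@@](C)(OO[Si](CC)(CC)CC)C[C@H](C)C=O
F12 | step 11 | methyl (4R,6S,8S)-9-(acetyloxy)-4,6,8-trimethyl-3-oxo-6-[(triethylsilyl)peroxy]nonanoate | COC(=O)CC(=O)[C@H](C)C[C@@](C)(OO[Si](CC)(CC)CC)C[C@H](C)COC(C)=O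
F13 | step 11 | methyl (4R,6S,8S)-9-hydroxy-4,6,8-trimethyl-3-oxo-6-[(triethylsilyl)peroxy]nonanoate | COC(=O)CC(=O)[C@H](C)C[C@@](C)(OO[Si](CC)(CC)CC)C[C@H](C)CO
F14 | step 11 | methyl (4R,6S,8S)-4,6,8-trimethyl-3,9-dioxo-6-[(triethylsilyl)peroxy]nonanoate | COC(=O)CC(=O)[C@H](C)C[C@@](C)(OO[Si](CC)(CC)CC)C[C@H](C)C=O
F15 | step 11 | methyl (4R,6S,8S,9Z)-4,6,8-trimethyl-3-oxo-16-phenyl-6-[(triethylsilyl)peroxy]hexadec-9-enoate | COC(=O)CC(=O)[C@H](C)C[C@@](C)(OO[Si](CC)(CC)CC)C[C@H](C)/C=C\CCCCCCc1ccccc1
A1 | alternative 1 | (3R,6S)-3,6-dimethylcyclohept-4-en-1-one (cis, meso) | O=C1C[C@H](C)C=C[C@H](C)C1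
A2 | alternative 2 | methyl (3R)-3-methyl-11-phenylundecanoate | COC(=O)C[C@H](C)CCCCCCCCc1ccccc1
A3 | alternative 2 | (3R)-5-methoxy-3-methyl-5-oxopentanoic acid | COC(=O)C[C@H](C)CC(=O)O
A4 | alternative 2 | 8-phenyloctanoic acid | OC(=O)CCCCCCCc1ccccc1
A5 | alternative 3 | methyl (2R,6R)-2,6-dimethyl-4-oxo-14-phenyltetradecanoate | COC(=O)[C@H](C)CC(=O)C[C@H](C)CCCCCCCCc1ccccc1
A6 | alternative 3 | S-ethyl (3R)-3-methyl-11-phenylundecanethioate | CCSC(=O)C[C@H](C)CCCCCCCCc1ccccc1
A7 | alternative 3 | [(2S)-3-methoxy-2-methyl-3-oxopropyl]zinc iodide | COC(=O)[C@H](C)C[Zn]I
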